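**Plan**

- Retrosynthetic cuts, in order: the two C8–C(=O) bonds (acyl groups removed as a Weinreb amide); the O1–C2 and C2–CH3 bonds of both pyran rings (back to two dihydrocoumarin lactones); the two O1–C8a bonds (back to two indan-1-ones); the two aryl–CH bonds at the bridge; and C3–C3a of each indanone (back to an aryl vinyl ketone).
- Forward, a Nazarov closure gives the five-membered ring of 5-bromo-4,6-dimethoxyindan-1-one. Two such units, as ketals, are joined at the ester carbon of methyl 6-methylheptanoate, the carbinol is reduced to the CH bridge, and the methyl ethers are exchanged for benzyl ethers.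
- Both cyclopentanone rings are then expanded to six-membered lactones by oxygen insertion. MeMgBr and mild acid turn the lactones into the 2,2-dimethylpyran rings, and C8 is brominated, lithiated and acylated before hydrogenolysis.
- Stereochemistry: both (R) centres come unchanged from (R)-2-methylbutanoic acid through its Weinreb amide. The bridge carbon carries two identical arms and is not a stereocentre.
- Enabling feature: in each chroman ring O1 is bonded to C8a, the aromatic carbon para to the bridge-bearing C6 and meta to O5 and O7. Deleting O1 contracts the pyran to the five-membered ring of an indan-1-one whose C1 sits on that same carbon, so an aryl shift to oxygen places O1 there and cannot produce the isomer closed on the C5 oxygen.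

Key step: step 9

Remark: 4-bromo-3,5-dimethoxybenzaldehyde is taken as purchasable; methyl ethers are carried as far as the bis-indanone because they tolerate the superacid ring closure and the ionic reduction, and are exchanged for benzyl ethers before the oxidation.

**Route**

Step 1
Reactants: 1 4-bromo-3,5-dimethoxybenzaldehyde; 2 vinylmagnesium bromide
Product: 3 1-(4-bromo-3,5-dimethoxyphenyl)prop-2-en-1-ol (racemic)
Conditions: vinylMgBr (1.2 equiv), THF, −78 → 0 °C; aq. NH4Cl
Reagents that add atoms: vinylmagnesium bromide 2, C=C[Mg]Br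
Why: The vinyl Grignard reagent adds 1,2 to the aromatic aldehyde (Grignard addition) much faster than it can touch the hindered aryl bromide, and the racemic carbinol centre formed here is erased by the oxidation in step 2.

Step 2
Reactants: 3 1-(4-bromo-3,5-dimethoxyphenyl)prop-2-en-1-ol
Product: 5 5-bromo-4,6-dimethoxyindan-1-one, via aryl vinyl ketone 4 (not isolated)
Conditions: MnO2 (activated, 10 equiv), CH2Cl2, rt; filter through Celite; filtrate added slowly to TfOH (5 equiv), CH2Cl2 (0.02 M), 0 °C → rt
Reagents that add atoms: none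
Why: MnO2 oxidises the allylic and benzylic alcohol, and in TfOH the O-protonated aryl vinyl ketone should undergo a Nazarov-type 4π electrocyclisation onto the ring carbon that is ortho to one methoxy group and para to the other, the two candidate carbons being equivalent by symmetry, so that a single indan-1-one with its carbonyl meta to both oxygens is expected.

Step 3
Reactants: 5 5-bromo-4,6-dimethoxyindan-1-one
Product: 6 5'-bromo-4',6'-dimethoxy-2',3'-dihydrospiro[1,3-dioxolane-2,1'-indene]
Conditions: HOCH2CH2OH (5 equiv), p-TsOH·H2O (5 mol%), toluene, reflux, Dean–Stark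
Reagents that add atoms: ethylene glycol, OCCO
Why: Acid-catalysed ketalisation with azeotropic removal of water masks the ketone as a dioxolane that is inert to the organolithium and organocerium reagents of step 5.

Step 4
Reactants: 7 6-methylheptanoic acid
Product: 8 methyl 6-methylheptanoate
Conditions: MeOH, H2SO4 (cat.), reflux
Reagents that add atoms: methanol, CO
Why: Fischer esterification in excess methanol turns the acid into an electrophile that can accept two aryl groups at its carbonyl carbon.

Step 5
Reactants: 6 5'-bromo-4',6'-dimethoxy-2',3'-dihydrospiro[1,3-dioxolane-2,1'-indene] (2.2 equiv); 8 methyl 6-methylheptanoate (1.0 equiv)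
Product: 12 1,1-bis(4',6'-dimethoxy-2',3'-dihydrospiro[1,3-dioxolane-2,1'-inden]-5'-yl)-6-methylheptan-1-ol, via aryllithium 9 (not isolated), via arylcerium dichloride 10 (not isolated), via aryl alkyl ketone 11 (not isolated)
Conditions: n-BuLi (2.2 equiv), THF, −78 °C; anhydrous CeCl3 (2.4 equiv), THF, −78 °C; 8, −78 → 0 °C; aq. NH4Cl
Reagents that add atoms: methyl 6-methylheptanoate 8, CC(C)CCCCC(=O)OC
Why: Bromine–lithium exchange at the carbon flanked by two methoxy groups is fast at −78 °C, and transmetalation to the less basic, strongly oxophilic organocerium reagent (CeCl3-mediated carbonyl addition) should let two aryl groups add to the ester carbon while enolisation of the intermediate ketone 11 is suppressed.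

Step 6
Reactants: 12 1,1-bis(4',6'-dimethoxy-2',3'-dihydrospiro[1,3-dioxolane-2,1'-inden]-5'-yl)-6-methylheptan-1-ol
Product: 14 5,5'-(6-methylheptane-1,1-diyl)bis(4,6-dimethoxyindan-1-one), via diketo carbinol 13 (not isolated)
Conditions: CF3CO2H (10 equiv), H2O (10 equiv), CH2Cl2, 0 °C → rt; then Et3SiH (3 equiv), 0 °C; aq. NaHCO3
Reagents that add atoms: water, O
Why: Aqueous TFA hydrolyses both dioxolanes, and the tertiary carbinol then ionises to a carbenium ion stabilised by four ortho methoxy groups that Et3SiH captures (ionic hydrogenation), which should be far faster at 0 °C than silane reduction of the indanone carbonyls, whose benzylic cations would gain nothing from the meta methoxy groups.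

Step 7
Reactants: 14 5,5'-(6-methylheptane-1,1-diyl)bis(4,6-dimethoxyindan-1-one)
Product: 15 5,5'-(6-methylheptane-1,1-diyl)bis(4,6-dihydroxyindan-1-one)
Conditions: BBr3 (6 equiv), CH2Cl2, −78 °C → rt; then H2O, 0 °C
Reagents that add atoms: none
Why: BBr3 cleaves the four aryl methyl ethers by complexation and bromide attack on methyl (boron tribromide ether cleavage), and the ketone para to each bridge-bearing carbon disfavours ipso protonation there, so the diarylmethine should survive.

Step 8
Reactants: 15 5,5'-(6-methylheptane-1,1-diyl)bis(4,6-dihydroxyindan-1-one)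
Product: 16 5,5'-(6-methylheptane-1,1-diyl)bis[4,6-bis(benzyloxy)indan-1-one]
Conditions: BnBr (5 equiv), K2CO3 (6 equiv), DMF, 50 °C
Reagents that add atoms: benzyl bromide, BrCc1ccccc1
Why: Williamson etherification of the four phenoxides installs benzyl ethers that withstand peracid, Grignard reagent, mild acid and organolithium and can be removed at the end by neutral hydrogenolysis.

Step 9
Reactants: 16 5,5'-(6-methylheptane-1,1-diyl)bis[4,6-bis(benzyloxy)indan-1-one]
Product: 17 6,6'-(6-methylheptane-1,1-diyl)bis[5,7-bis(benzyloxy)chroman-2-one]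
Conditions: mCPBA (3 equiv), CF3CO2H (1 equiv), CH2Cl2, 0 °C → rt, dark; aq. Na2SO3/NaHCO3
Reagents that add atoms: mCPBA (3-chloroperoxybenzoic acid), OOC(=O)c1cccc(Cl)c1
Why: The peracid adds to each acid-activated indanone carbonyl to give a Criegee adduct, from which the aromatic carbon C7a shifts from C1 to the proximal peroxide oxygen as 3-chlorobenzoate leaves (Baeyer–Villiger oxidation). The closest known reaction type is the peracid oxidation of 1-indanones to 3,4-dihydrocoumarins, in which the aryl group migrates in preference to the ring methylene. Each six-membered lactone arises by ring expansion of a five-membered ketone ring through this 1,2-shift (insertion of one oxygen between C1 and C7a), not by an end-to-end cyclisation, and both O1–C8a bonds are made in this way. No stereocentre is created, and the bridge carbon stays non-stereogenic because both arms react identically. The step needs aryl-over-methylene migration and oxidation at the ketones only: the migrating sp2 carbon is para to the alkyl bridge and ortho to the ring alkyl carbon, which supports the developing positive charge, while both benzyloxy groups are meta to the carbonyl and so do not deactivate it as a vinylogous ester would. The benzyl ethers keep the rings non-phenolic, so the peracid should find no other site to attack, and no other ketone is present.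

Step 10
Reactants: 17 6,6'-(6-methylheptane-1,1-diyl)bis[5,7-bis(benzyloxy)chroman-2-one]; 18 methylmagnesium bromide
Product: 20 6,6'-(6-methylheptane-1,1-diyl)bis[5,7-bis(benzyloxy)-2,2-dimethylchromane], via tetraol 19 (not isolated)
Conditions: MeMgBr (6 equiv), THF, 0 °C → rt; aq. NH4Cl; crude in CH2Cl2, p-TsOH·H2O (10 mol%), rt
Reagents that add atoms: methylmagnesium bromide 18, C[Mg]Br
Why: Each aryl ester lactone takes up two methyl groups (double Grignard addition) to release the O1 phenol and a tertiary alcohol, and mild acid then ionises the tertiary alcohol, which is trapped by the only free phenolic oxygen (acid-catalysed cycloetherification) to close each 2,2-dimethylpyran ring, the C5 and C7 oxygens being blocked as benzyl ethers and the acid kept catalytic at room temperature to spare the electron-rich diarylmethine.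

Step 11
Reactants: 20 6,6'-(6-methylheptane-1,1-diyl)bis[5,7-bis(benzyloxy)-2,2-dimethylchromane]
Product: 21 6,6'-(6-methylheptane-1,1-diyl)bis[5,7-bis(benzyloxy)-8-bromo-2,2-dimethylchromane]
Conditions: NBS (2.1 equiv), CH2Cl2/MeCN, 0 °C, dark
Reagents that add atoms: N-bromosuccinimide, O=C1CCC(=O)N1Br
Why: Electrophilic aromatic bromination with NBS should occur at C8, the only unsubstituted carbon of each trioxygenated ring, which is ortho to O1 and O7 and para to O5.

Step 12
Reactants: 22 (R)-2-methylbutanoic acid
Product: 23 (R)-N-methoxy-N,2-dimethylbutanamide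
Conditions: CDI (1.1 equiv), CH2Cl2, 0 °C → rt; MeNH(OMe)·HCl (1.2 equiv), rt
Reagents that add atoms: N,O-dimethylhydroxylamine hydrochloride, CNOC.Cl
Why: Activation as the acyl imidazolide and aminolysis (Weinreb amide synthesis) needs neither a strong base nor a ketene-prone acid chloride, so the (R) centre of the acid should be carried over unchanged.

Step 13
Reactants: 21 6,6'-(6-methylheptane-1,1-diyl)bis[5,7-bis(benzyloxy)-8-bromo-2,2-dimethylchromane]; 23 (R)-N-methoxy-N,2-dimethylbutanamide (3 equiv)
Product: 25 6,6'-(6-methylheptane-1,1-diyl)bis{5,7-bis(benzyloxy)-2,2-dimethyl-8-[(R)-2-methylbutanoyl]chromane}, via dilithio compound 24 (not isolated)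
Conditions: t-BuLi (4.2 equiv), THF, −78 °C; 23, −78 → −20 °C; aq. NH4Cl at −20 °C
Reagents that add atoms: (R)-N-methoxy-N,2-dimethylbutanamide 23, CC[C@@H](C)C(=O)N(C)OC
Why: Bromine–lithium exchange with two equivalents of t-BuLi per bromide gives the C8 aryllithium, which adds to the Weinreb amide to form a chelated tetrahedral intermediate that can neither over-add nor enolise before the quench (Weinreb ketone synthesis), so both (R) centres should be transferred intact from 23.

Step 14
Reactants: 25 6,6'-(6-methylheptane-1,1-diyl)bis{5,7-bis(benzyloxy)-2,2-dimethyl-8-[(R)-2-methylbutanoyl]chromane}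
Product: 26 6,6'-(6-methylheptane-1,1-diyl)bis{5,7-dihydroxy-2,2-dimethyl-8-[(R)-2-methylbutanoyl]chromane} (CNP0324275.1)
Conditions: H2 (1 atm), 10% Pd/C, EtOAc/EtOH, rt
Reagents that add atoms: none
Why: Hydrogenolysis of the four benzyl ethers over Pd/C is a neutral debenzylation that should leave the hindered, hydrogen-bonded aryl ketones, the pyran rings and the two (R) centres untouched.

**Compound list**

1 | 4-bromo-3,5-dimethoxybenzaldehyde | COc1cc(C=O)cc(OC)c1Br | starting material
2 | vinylmagnesium bromide | C=C[Mg]Br | starting material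
3 | 1-(4-bromo-3,5-dimethoxyphenyl)prop-2-en-1-ol (racemic) | COc1cc(C(O)C=C)cc(OC)c1Br | intermediate
4 | 1-(4-bromo-3,5-dimethoxyphenyl)prop-2-en-1-one (aryl vinyl ketone, formed and consumed in step 2) | COc1cc(C(=O)C=C)cc(OC)c1Br | intermediate
5 | 5-bromo-4,6-dimethoxyindan-1-one | COc1cc2C(=O)CCc2c(OC)c1Br | intermediate
6 | 5'-bromo-4',6'-dimethoxy-2',3'-dihydrospiro[1,3-dioxolane-2,1'-indene] | COc1cc2c(CCC23OCCO3)c(OC)c1Br | intermediate
7 | 6-methylheptanoic acid | CC(C)CCCCC(=O)O | starting material
8 | methyl 6-methylheptanoate | CC(C)CCCCC(=O)OC | intermediate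
9 | (4',6'-dimethoxy-2',3'-dihydrospiro[1,3-dioxolane-2,1'-inden]-5'-yl)lithium (aryllithium, formed and consumed in step 5) | [Li]c1c(OC)cc2c(c1OC)CCC23OCCO3 | intermediate
10 | dichloro(4',6'-dimethoxy-2',3'-dihydrospiro[1,3-dioxolane-2,1'-inden]-5'-yl)cerium (arylcerium dichloride, formed and consumed in step 5) | Cl[Ce](Cl)c1c(OC)cc2c(c1OC)CCC23OCCO3 | intermediate
11 | 1-(4',6'-dimethoxy-2',3'-dihydrospiro[1,3-dioxolane-2,1'-inden]-5'-yl)-6-methylheptan-1-one (aryl alkyl ketone, formed and consumed in step 5) | CC(C)CCCCC(=O)c1c(OC)cc2c(c1OC)CCC23OCCO3 | intermediate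
12 | 1,1-bis(4',6'-dimethoxy-2',3'-dihydrospiro[1,3-dioxolane-2,1'-inden]-5'-yl)-6-methylheptan-1-ol | CC(C)CCCCC(O)(c1c(OC)cc2c(c1OC)CCC23OCCO3)c1c(OC)cc2c(c1OC)CCC23OCCO3 | intermediate
13 | 5,5'-(1-hydroxy-6-methylheptane-1,1-diyl)bis(4,6-dimethoxyindan-1-one) (diketo carbinol, formed and consumed in step 6) | CC(C)CCCCC(O)(c1c(OC)cc2C(=O)CCc2c1OC)c1c(OC)cc2C(=O)CCc2c1OC | intermediate
14 | 5,5'-(6-methylheptane-1,1-diyl)bis(4,6-dimethoxyindan-1-one) | CC(C)CCCCC(c1c(OC)cc2C(=O)CCc2c1OC)c1c(OC)cc2C(=O)CCc2c1OC | intermediate
15 | 5,5'-(6-methylheptane-1,1-diyl)bis(4,6-dihydroxyindan-1-one) | CC(C)CCCCC(c1c(O)cc2C(=O)CCc2c1O)c1c(O)cc2C(=O)CCc2c1O | intermediate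
16 | 5,5'-(6-methylheptane-1,1-diyl)bis[4,6-bis(benzyloxy)indan-1-one] | CC(C)CCCCC(c1c(OCc2ccccc2)cc2C(=O)CCc2c1OCc1ccccc1)c1c(OCc2ccccc2)cc2C(=O)CCc2c1OCc1ccccc1 | intermediate
17 | 6,6'-(6-methylheptane-1,1-diyl)bis[5,7-bis(benzyloxy)chroman-2-one] | CC(C)CCCCC(c1c(OCc2ccccc2)cc2OC(=O)CCc2c1OCc1ccccc1)c1c(OCc2ccccc2)cc2OC(=O)CCc2c1OCc1ccccc1 | intermediate
18 | methylmagnesium bromide | C[Mg]Br | starting material
19 | 4,4'-(6-methylheptane-1,1-diyl)bis[3,5-bis(benzyloxy)-2-(3-hydroxy-3-methylbutyl)phenol] (tetraol, formed and consumed in step 10) | CC(C)CCCCC(c1c(OCc2ccccc2)cc(O)c(CCC(C)(C)O)c1OCc1ccccc1)c1c(OCc2ccccc2)cc(O)c(CCC(C)(C)O)c1OCc1ccccc1 | intermediate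
20 | 6,6'-(6-methylheptane-1,1-diyl)bis[5,7-bis(benzyloxy)-2,2-dimethylchromane] | CC(C)CCCCC(c1c(OCc2ccccc2)cc2OC(C)(C)CCc2c1OCc1ccccc1)c1c(OCc2ccccc2)cc2OC(C)(C)CCc2c1OCc1ccccc1 | intermediate
21 | 6,6'-(6-methylheptane-1,1-diyl)bis[5,7-bis(benzyloxy)-8-bromo-2,2-dimethylchromane] | CC(C)CCCCC(c1c(OCc2ccccc2)c(Br)c2OC(C)(C)CCc2c1OCc1ccccc1)c1c(OCc2ccccc2)c(Br)c2OC(C)(C)CCc2c1OCc1ccccc1 | intermediate
22 | (R)-2-methylbutanoic acid | CC[C@@H](C)C(=O)O | starting material
23 | (R)-N-methoxy-N,2-dimethylbutanamide | CC[C@@H](C)C(=O)N(C)OC | intermediate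
24 | 8,8'-dilithio-6,6'-(6-methylheptane-1,1-diyl)bis[5,7-bis(benzyloxy)-2,2-dimethylchromane] (dilithio compound, formed and consumed in step 13) | CC(C)CCCCC(c1c(OCc2ccccc2)c([Li])c2OC(C)(C)CCc2c1OCc1ccccc1)c1c(OCc2ccccc2)c([Li])c2OC(C)(C)CCc2c1OCc1ccccc1 | intermediate
25 | 6,6'-(6-methylheptane-1,1-diyl)bis{5,7-bis(benzyloxy)-2,2-dimethyl-8-[(R)-2-methylbutanoyl]chromane} | CC[C@@H](C)C(=O)c1c(OCc2ccccc2)c(C(CCCCC(C)C)c2c(OCc3ccccc3)c3c(c(C(=O)[C@H](C)CC)c2OCc2ccccc2)OC(C)(C)CC3)c(OCc2ccccc2)c2c1OC(C)(C)CC2 | intermediate
26 | 6,6'-(6-methylheptane-1,1-diyl)bis{5,7-dihydroxy-2,2-dimethyl-8-[(R)-2-methylbutanoyl]chromane} (CNP0324275.1) | CC[C@@H](C)C(=O)c1c(O)c(C(CCCCC(C)C)c2c(O)c3c(c(C(=O)[C@H](C)CC)c2O)OC(C)(C)CC3)c(O)c2c1OC(C)(C)CC2 | target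

**Step count**

Total: 14 steps. Longest linear sequence: 12 steps (steps 1–3, 5–11, 13 and 14); steps 4 and 12 prepare the two side-chain building blocks.

**Steps most likely to fail, with fallbacks**

Step 5. The second aryl transfer may stall at ketone 11: the carbonyl is shielded by two ortho methoxy groups, and the crowded aryl metal may act as a base and enolise it, returning ketone and debrominated arene on work-up. The fallback sets out from 6 and makes the last bridge bond from an alkyl nucleophile and a ketone that cannot enolise. Bromine–lithium exchange of 6 (n-BuLi, THF, −78 °C) and addition of ethyl formate (0.5 equiv) should give bis(4',6'-dimethoxy-2',3'-dihydrospiro[1,3-dioxolane-2,1'-inden]-5'-yl)methanol F1. Oxidation with Dess–Martin periodinane should give bis(4',6'-dimethoxy-2',3'-dihydrospiro[1,3-dioxolane-2,1'-inden]-5'-yl)methanone F2. Addition of 5-methylhexyllithium (from 1-bromo-5-methylhexane and t-BuLi, Et2O, −78 °C) to this diaryl ketone should then give carbinol 12, where the route is rejoined.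

Step 9. The ring methylene may migrate in competition with the aryl carbon, giving isochromanone-type lactones. Alternatively, once the first oxygen is in place the peracid may attack the now trioxygenated ring, or peracid addition to the second ketone may be slow. The fallback sets out from 16 and keeps the aryl shift to oxygen but runs it through a cationic hydroperoxide rearrangement, for which aryl migration is strongly preferred. MeMgBr should add to both ketones to give 5,5'-(6-methylheptane-1,1-diyl)bis[4,6-bis(benzyloxy)-1-methylindan-1-ol] F3. Treatment with H2O2 and BF3·OEt2 in CH2Cl2 at 0 °C should form the tertiary benzylic hydroperoxides, which undergo Hock rearrangement and hydrolysis to 4,4'-(6-methylheptane-1,1-diyl)bis[3,5-bis(benzyloxy)-2-(3-oxobutyl)phenol] F4. A second treatment with MeMgBr should give tetraol 19, which is cyclised as in step 10 to rejoin the route at 20.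

Step 13. The doubly ortho-substituted aryllithium may add only sluggishly to the α-branched amide and instead be protonated, or may attack the N-methoxy group, so that acylation of both rings stays incomplete. The fallback sets out from 21 and replaces acyl substitution by addition to an aldehyde followed by oxidation. Reduction of 23 with DIBAL-H (THF, −78 °C) should give (R)-2-methylbutanal F5, used cold and at once. The dilithio compound made from 21 as in step 13 should add to it to give 6,6'-(6-methylheptane-1,1-diyl)bis{5,7-bis(benzyloxy)-8-[(2R)-1-hydroxy-2-methylbutyl]-2,2-dimethylchromane} F6 as a mixture of carbinol epimers. Oxidation with Dess–Martin periodinane buffered with NaHCO3, a non-basic method that should not touch the α-centres, then gives 25, where the route is rejoined.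

**Further compounds**

F1 | step 5 | bis(4',6'-dimethoxy-2',3'-dihydrospiro[1,3-dioxolane-2,1'-inden]-5'-yl)methanol | OC(c1c(OC)cc2c(c1OC)CCC23OCCO3)c1c(OC)cc2c(c1OC)CCC23OCCO3
F2 | step 5 | bis(4',6'-dimethoxy-2',3'-dihydrospiro[1,3-dioxolane-2,1'-inden]-5'-yl)methanone | O=C(c1c(OC)cc2c(c1OC)CCC23OCCO3)c1c(OC)cc2c(c1OC)CCC23OCCO3
F3 | step 9 | 5,5'-(6-methylheptane-1,1-diyl)bis[4,6-bis(benzyloxy)-1-methylindan-1-ol] | CC(C)CCCCC(c1c(OCc2ccccc2)cc2c(c1OCc1ccccc1)CCC2(C)O)c1c(OCc2ccccc2)cc2c(c1OCc1ccccc1)CCC2(C)O
F4 | step 9 | 4,4'-(6-methylheptane-1,1-diyl)bis[3,5-bis(benzyloxy)-2-(3-oxobutyl)phenol] | CC(C)CCCCC(c1c(OCc2ccccc2)cc(O)c(CCC(C)=O)c1OCc1ccccc1)c1c(OCc2ccccc2)cc(O)c(CCC(C)=O)c1OCc1ccccc1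
F5 | step 13 | (R)-2-methylbutanal | CC[C@@H](C)C=O
F6 | step 13 | 6,6'-(6-methylheptane-1,1-diyl)bis{5,7-bis(benzyloxy)-8-[(2R)-1-hydroxy-2-methylbutyl]-2,2-dimethylchromane} | CC[C@@H](C)C(O)c1c(OCc2ccccc2)c(C(CCCCC(C)C)c2c(OCc3ccccc3)c3c(c(C(O)[C@H](C)CC)c2OCc2ccccc2)OC(C)(C)CC3)c(OCc2ccccc2)c2c1OC(C)(C)CC2
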